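## Retrosynthetic overview

1. Target 20 ⇐ diol 19: Pd-catalysed cyclocarbonylation of the C6-hydroxyl/C7-ethynyl pair closes the α-methylene lactone last.
2. 19 ⇐ 16 ⇐ 15: Criegee 1,2-shift of C6 from C1 to oxygen in a trans-decalin β-acetoxy peracetate; the C1–C6 ring-fusion bond becomes C1=O and C6–O (6/6 bicycle → ten-membered ring, retention at C6).
3. 15 ⇐ 14 ⇐ 13: epoxidation and trans-diaxial perhydrolysis of a tetrasubstituted C1=C10 octalin.
4. 13 ⇐ 9 ⇐ 5 + 6: Stork–Robinson annulation builds ring B; deconjugation and hydride reduction set C4 and C3.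
5. 5 ⇐ 1: ring A from (R)-4-hydroxycyclohexenone. Ring order: A (bought) → B → ten-membered ring → lactone.

Assumption: (R)-4-hydroxycyclohex-2-en-1-one (eight non-hydrogen atoms) is available enantiopure.

Locants: C1–C13 below are those of the target (C1 ketone, C3 OH, C4 Me, C6 lactone O, C7, C8 angelate, C10 Me/OAc, C11–C13 acrylate). Ring A = C1, C10, C9, C8, C7, C6; ring B = C1–C6; the two rings share the C1–C6 bond until step 10. The methyl-bearing C10 is carried as an epimer mixture until it becomes sp2 in step 5.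

## Route

Step 1
Reactants: 1 (R)-4-hydroxycyclohex-2-en-1-one
Product: 2 (4R)-4-hydroxy-6-methylcyclohex-2-en-1-one
Conditions: LiN(i-Pr)2 (2.2 equiv), THF, −78 °C; MeI (1.1 equiv), −78 → −40 °C; aq NH4Cl
Reagents that add atoms: iodomethane CI
Why: Dianion α′-alkylation of an enone, in which the first equivalent of base makes the lithium alkoxide, the second gives the kinetic cross-conjugated enolate, and MeI methylates carbon while the alkoxide is inert at −78 °C; the new centre (C10) is uncontrolled and is erased in step 5.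

Step 2
Reactants: 2 (4R)-4-hydroxy-6-methylcyclohex-2-en-1-one
Product: 3 (4R,5R)-5-ethynyl-4-hydroxy-2-methylcyclohexan-1-one
Conditions: HC≡CMgBr (3.5 equiv), THF, −20 °C → rt; aq NH4Cl
Reagents that add atoms: ethynylmagnesium bromide C#C[Mg]Br
Why: Hydroxyl-directed (ligand-assisted) conjugate addition, in which the magnesium alkoxide at C8 binds the alkynyl Grignard and delivers it to the β-carbon C7 on its own face, so the ethynyl group ends cis to the C8 oxygen.

Step 3
Reactants: 3 (4R,5R)-5-ethynyl-4-hydroxy-2-methylcyclohexan-1-one, 4 angelic acid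
Product: 5 (1R,2R)-2-ethynyl-5-methyl-4-oxocyclohexyl (Z)-2-methylbut-2-enoate
Conditions: 4, 2,4,6-Cl3C6H2COCl, Et3N, PhMe, rt; then 3, DMAP, 0 °C → rt
Reagents that add atoms: none
Why: Yamaguchi esterification through the mixed anhydride acylates the secondary alcohol under conditions mild enough to keep the Z (angelate) geometry; no stereocentre is touched.

Step 4
Reactants: 5 (1R,2R)-2-ethynyl-5-methyl-4-oxocyclohexyl (Z)-2-methylbut-2-enoate, 6 3-methylbut-3-en-2-one
Product: 9 ring A/ring B bicyclic enone (C3 ketone; C1=C2), via pyrrolidine enamine 7 (not isolated), via 1,5-diketone 8 (not isolated)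
Conditions: pyrrolidine (1.3 equiv), 4 Å MS, PhMe, 40 °C; then 6 (1.5 equiv), 1,4-dioxane, 60 °C; then AcOH/NaOAc/H2O, 80 °C
Reagents that add atoms: none
Why: Stork enamine Michael addition followed by Robinson aldol condensation, in which the less substituted enamine (toward C6) attacks the enone anti to the neighbouring ethynyl group (C6–C5 bond trans to C7-ethynyl) and the C4 methyl, α to the new ketone, settles equatorial (cis-1,3 to the C6–C7 bond).

Step 5
Reactants: 9 ring A/ring B bicyclic enone
Product: 11 β,γ-unsaturated ketone (C3 ketone; tetrasubstituted C1=C10), via dienol methyl ether 10 (not isolated)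
Conditions: HC(OMe)3 (3 equiv), TsOH·H2O (5 mol%), MeOH/1,4-dioxane, rt; then oxalic acid, H2O/THF, 0 °C
Reagents that add atoms: water O (carbonyl oxygen of 11); trimethyl orthoformate COC(OC)OC (methoxy group of 10 only)
Why: Deconjugation through the thermodynamic heteroannular dienol ether (the fully substituted C1=C10 position, as in 6-methyl-19-nor-steroid 3,5-dienol ethers) followed by kinetic C2 protonation on weak-acid hydrolysis; H-6 is not touched and C10 loses its stereocentre.

Step 6
Reactants: 11 β,γ-unsaturated ketone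
Product: 12 (3R)-homoallylic alcohol (axial 3-OH cis to 4-Me)
Conditions: LiBH(s-Bu)3 (1.2 equiv), THF, −78 °C; aq NH4Cl
Reagents that add atoms: none
Why: Bulky-hydride (Selectride) reduction, in which equatorial attack on the ring B ketone gives the axial alcohol cis to the equatorial C4 methyl, as in the reduction of 2-methylcyclohexanones and 5-en-3-one steroids.

Step 7
Reactants: 12 (3R)-homoallylic alcohol
Product: 13 3-O-tert-butyldimethylsilyl ether of 12
Conditions: TBSOTf (1.3 equiv), 2,6-lutidine, CH2Cl2, −78 → 0 °C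
Reagents that add atoms: tert-butyldimethylsilyl trifluoromethanesulfonate CC(C)(C)[Si](C)(C)OS(=O)(=O)C(F)(F)F
Why: Standard silyl-triflate protection of a hindered axial alcohol; it keeps C3–OH out of the acetylation in step 10 and shields the lower face of C1 in step 8.

Step 8
Reactants: 13 3-O-tert-butyldimethylsilyl ether of 12
Product: 14 1,10-epoxide (oxygen syn to H-6)
Conditions: mCPBA (1.2 equiv), NaHCO3, CH2Cl2, −20 → 0 °C
Reagents that add atoms: 3-chloroperoxybenzoic acid OOC(=O)c1cccc(Cl)c1
Why: Prilezhaev epoxidation of the only electron-rich alkene (alkyne and enoate are inert), with the peracid approaching anti to the axial C3 silyloxy group that is 1,3-diaxial to the lower lobe at C1; this fixes the C10–O configuration of the target.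

Step 9
Reactants: 14 1,10-epoxide
Product: 15 trans-decalin 1-hydroperoxide 10-alcohol
Conditions: H2O2 (ca. 3 M in Et2O, 10 equiv), H3PMo12O40 (2 mol%), Et2O, 0 °C
Reagents that add atoms: hydrogen peroxide OO
Why: Acid-catalysed epoxide perhydrolysis under Fürst–Plattner (trans-diaxial) control, in which H2O2 attacks the ring-fusion carbon C1 with inversion from the lower face, so C10 keeps its oxygen (10S, axial) and C1 carries an axial hydroperoxide anti to H-6.

Step 10
Reactants: 15 trans-decalin 1-hydroperoxide 10-alcohol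
Product: 19 ten-membered 3,6-dihydroxy-1-ketone, via acetoxy peracetate 16 (not isolated), via bridged ketal acetate 17 (not isolated), via silyl-protected keto alcohol 18 (not isolated)
Conditions: Ac2O (4 equiv), DMAP (0.5 equiv), Et3N, CH2Cl2, 0 °C → rt; then (CF3)2CHOH, 35 °C; then aq HF, MeCN, 0 °C → rt
Reagents that add atoms: acetic anhydride CC(=O)OC(C)=O (acetyl of the C10 acetate); water O (C1 carbonyl oxygen)
Why: Proposed new method: an acylative Criegee ring expansion of a trans-diaxial β-hydroxy tert-hydroperoxide, in which Ac2O/DMAP esterifies both O–H groups (16) and, in the ionising medium, the peracetate O–O bond heterolyses with concerted 1,2-shift of the ring-fusion carbon C6 from C1 to oxygen with retention (giving 6S); C6 is expected to be the only migrating group because the axial peroxy group of the rigid trans-decalin can point only away from both rings, which puts the O–O bond anti to C1–C6 and excludes C2 and the acetoxy-bearing C10, and the resulting bridged oxocarbenium collapses to acylal 17, whose hydrolysis unveils the C1 ketone and C6–OH while HF also frees C3–OH; the closest known reaction type is the Criegee rearrangement of trans-9-decalyl peresters to 6-hydroxycyclodecanone, not yet shown for β-oxygenated hydroperoxides, which normally cleave toward the oxygenated carbon (Hock-type).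

Step 11
Reactants: 19 ten-membered 3,6-dihydroxy-1-ketone
Product: 20 target CNP0141210.3
Conditions: PdCl2 (5 mol%), PPh3 (10 mol%), SnCl2 (5 mol%), CO (7 atm), MeCN, 65 °C
Reagents that add atoms: carbon monoxide [C-]#[O+]
Why: Norton-type palladium-catalysed cyclocarbonylation of a homopropargylic alcohol (alkoxycarbonyl-palladium formation at C6–OH, syn insertion of the alkyne, protonolysis); only C6–OH can close a five-membered ring (C8–O is acylated, C3–OH is remote), giving the cis-fused α-methylene lactone with all stereocentres untouched.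

## Compound list

1 | (R)-4-hydroxycyclohex-2-en-1-one | O=C1C=C[C@H](O)CC1 | starting material
2 | (4R)-4-hydroxy-6-methylcyclohex-2-en-1-one (C6 epimers) | CC1C[C@@H](O)C=CC1=O | intermediate
3 | (4R,5R)-5-ethynyl-4-hydroxy-2-methylcyclohexan-1-one (ethynyl cis to OH; C2 epimers) | CC1C[C@@H](O)[C@@H](C#C)CC1=O | intermediate
4 | angelic acid, (Z)-2-methylbut-2-enoic acid | OC(=O)/C(C)=C\C | starting material
5 | (1R,2R)-2-ethynyl-5-methyl-4-oxocyclohexyl (Z)-2-methylbut-2-enoate (C5 epimers) | CC1C[C@@H](OC(=O)/C(C)=C\C)[C@@H](C#C)CC1=O | intermediate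
6 | 3-methylbut-3-en-2-one | CC(=O)C(C)=C | starting material
7 | pyrrolidine enamine of 5 (C1=C6 double bond) | CC1C[C@@H](OC(=O)/C(C)=C\C)[C@@H](C#C)C=C1N2CCCC2 | intermediate
8 | 1,5-diketone: 5 carrying a 2-methyl-3-oxobutyl chain at C6, trans to the C7 ethynyl group (C4 and C10 epimers) | CC1C[C@@H](OC(=O)/C(C)=C\C)[C@@H](C#C)[C@H](CC(C)C(C)=O)C1=O | intermediate
9 | bicyclic enone: C3 ketone, C1=C2 alkene, 4-Me equatorial (cis to the C6–C7 bond), H-6 cis to 7-ethynyl, 8-angeloyloxy cis to ethynyl, 10-Me (epimers) | O=C1C=C2C(C)C[C@@H](OC(=O)/C(C)=C\C)[C@@H](C#C)[C@@H]2C[C@@H]1C | intermediate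
10 | dienol methyl ether of 9: 3-methoxy-2,1(10)-diene | COC1=CC2=C(C)C[C@@H](OC(=O)/C(C)=C\C)[C@@H](C#C)[C@@H]2C[C@@H]1C | intermediate
11 | β,γ-unsaturated ketone: C3 ketone, tetrasubstituted C1=C10 alkene | O=C1CC2=C(C)C[C@@H](OC(=O)/C(C)=C\C)[C@@H](C#C)[C@@H]2C[C@@H]1C | intermediate
12 | (3R)-alcohol of 11: axial 3-OH cis to 4-Me | O[C@@H]1CC2=C(C)C[C@@H](OC(=O)/C(C)=C\C)[C@@H](C#C)[C@@H]2C[C@@H]1C | intermediate
13 | 3-O-tert-butyldimethylsilyl ether of 12 | CC(C)(C)[Si](C)(C)O[C@@H]1CC2=C(C)C[C@@H](OC(=O)/C(C)=C\C)[C@@H](C#C)[C@@H]2C[C@@H]1C | intermediate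
14 | 1,10-epoxide of 13, epoxide oxygen syn to H-6 and to the C8 ester | CC(C)(C)[Si](C)(C)O[C@@H]1C[C@@]23O[C@@]3(C)C[C@@H](OC(=O)/C(C)=C\C)[C@@H](C#C)[C@@H]2C[C@@H]1C | intermediate
15 | trans-fused decalin: axial C1 hydroperoxide anti to H-6, axial (10S) tertiary alcohol, 3-OTBS | CC(C)(C)[Si](C)(C)O[C@@H]1C[C@@]2(OO)[C@@](C)(O)C[C@@H](OC(=O)/C(C)=C\C)[C@@H](C#C)[C@@H]2C[C@@H]1C | intermediate
16 | C1 peracetate, C10 acetate of 15 | CC(C)(C)[Si](C)(C)O[C@@H]1C[C@@]2(OOC(C)=O)[C@@](C)(OC(C)=O)C[C@@H](OC(=O)/C(C)=C\C)[C@@H](C#C)[C@@H]2C[C@@H]1C | intermediate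
17 | bridged acylal: 1-acetoxy-1,6-epoxide (11-oxabicyclo[4.4.1]undecane core), 10-OAc, 8-angelate, 7-ethynyl, 3-OTBS | CC(C)(C)[Si](C)(C)O[C@@H]1C[C@@]2(OC(C)=O)O[C@@H](C[C@@H]1C)[C@H](C#C)[C@H](OC(=O)/C(C)=C\C)C[C@]2(C)OC(C)=O | intermediate
18 | ten-membered 6-hydroxy-1-ketone, 3-OTBS, 10-OAc, 8-angelate, 7-ethynyl | O[C@H]1C[C@H](C)[C@H](O[Si](C)(C)C(C)(C)C)CC(=O)[C@@](C)(OC(C)=O)C[C@@H](OC(=O)/C(C)=C\C)[C@H]1C#C | intermediate
19 | ten-membered 3,6-dihydroxy-1-ketone (3R,4S,6S,10S), 10-OAc, 8-angelate, 7-ethynyl | O[C@H]1C[C@H](C)[C@H](O)CC(=O)[C@@](C)(OC(C)=O)C[C@@H](OC(=O)/C(C)=C\C)[C@H]1C#C | intermediate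
20 | target: (3R,4S,6S,7S,8R,10S)-10-acetoxy-8-angeloyloxy-3-hydroxy-1-oxo-germacr-11(13)-en-12,6-olide | C=C1C(=O)O[C@H]2C[C@H](C)[C@H](O)CC(=O)[C@@](C)(OC(C)=O)C[C@@H](OC(=O)/C(C)=C\C)[C@@H]12 | target

## Step count and main risks

Total step count: 11. Longest linear sequence: 11 steps (1 → 20; 4 and 6 are bought and used directly).

Step 10, the new step, is the most exposed: the peracetate may ionise sluggishly, or the oxygenated C10 may compete in the shift. The fallback uses known chemistry only, sets out from 15 and comes back at 19. The hydroperoxide alone is acylated with 4-nitrobenzoyl chloride/pyridine in CH2Cl2 at −20 °C to give the tert-alkyl 4-nitroperbenzoate F1. The C10 hydroxyl is then acetylated (Ac2O, DMAP, CH2Cl2, 0 °C) to give the perester acetate F2. F2 is isolated and solvolysed in methanol at 40 °C, the classical thermal Criegee rearrangement of decalyl peresters, to give the bridged ketal 4-nitrobenzoate F3. Aqueous HF in MeCN then cleaves the acylal and, through 18, the silyl ether to give 19. This replaces the one-flask acetyl-triggered cascade by a stepwise sequence built on an isolated, more reactive perester.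

Step 8 relies on steric shielding by the axial C3 silyl ether alone, against an axial C8 ester on the other face, so the wrong epoxide may form. The fallback sets out from 13 and comes back at 14, and changes from steric to hydroxyl-directed control. The angelate is removed with i-Bu2AlH (CH2Cl2, −78 °C) to give the C8 homoallylic alcohol F4, whose hydroxyl lies on the required face. VO(acac)2/t-BuOOH (PhMe, 0 °C → rt) then delivers oxygen syn to it to give the epoxy alcohol F5. Re-esterification with 4 under the step 3 conditions gives 14.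

Step 4 can fail through C6 epimerisation (the ethynyl group is a small stereocontrol element), bridged-ketol formation or slow addition to the α-substituted enone. The fallback sets out from 5 and comes back at 9, using a preformed, regiodefined nucleophile instead of the enamine. Kinetic deprotonation (LiN(i-Pr)2, THF, −78 °C, Me3SiCl) gives the less substituted trimethylsilyl enol ether F6. TiCl4-mediated Mukaiyama–Michael addition to 6 (CH2Cl2, −78 °C) gives diketone 8 without equilibration. 8 is then cyclised and dehydrated separately (TsOH, PhH, reflux) to 9.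

Further compounds
F1 | step 10 | C1 4-nitroperbenzoate of 15 (C10–OH free) | CC(C)(C)[Si](C)(C)O[C@@H]1C[C@@]2(OOC(=O)c3ccc(cc3)[N+](=O)[O-])[C@@](C)(O)C[C@@H](OC(=O)/C(C)=C\C)[C@@H](C#C)[C@@H]2C[C@@H]1C
F2 | step 10 | C1 4-nitroperbenzoate, C10 acetate of 15 | CC(C)(C)[Si](C)(C)O[C@@H]1C[C@@]2(OOC(=O)c3ccc(cc3)[N+](=O)[O-])[C@@](C)(OC(C)=O)C[C@@H](OC(=O)/C(C)=C\C)[C@@H](C#C)[C@@H]2C[C@@H]1C
F3 | step 10 | bridged ketal 4-nitrobenzoate (4-nitrobenzoyl analogue of 17) | CC(C)(C)[Si](C)(C)O[C@@H]1C[C@@]2(OC(=O)c3ccc(cc3)[N+](=O)[O-])O[C@@H](C[C@@H]1C)[C@H](C#C)[C@H](OC(=O)/C(C)=C\C)C[C@]2(C)OC(C)=O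
F4 | step 8 | C8 alcohol from 13 (angelate removed) | CC(C)(C)[Si](C)(C)O[C@@H]1CC2=C(C)C[C@@H](O)[C@@H](C#C)[C@@H]2C[C@@H]1C
F5 | step 8 | 1,10-epoxy C8 alcohol (epoxide syn to the C8 hydroxyl) | CC(C)(C)[Si](C)(C)O[C@@H]1C[C@@]23O[C@@]3(C)C[C@@H](O)[C@@H](C#C)[C@@H]2C[C@@H]1C
F6 | step 4 | trimethylsilyl enol ether of 5 (C1=C6) | CC1C[C@@H](OC(=O)/C(C)=C\C)[C@@H](C#C)C=C1O[Si](C)(C)C
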